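Two numbers and one choice were asked, and I answered them with one quantity.

1. the flask with the highest amount of J, in percent of the E charged ("all alike" if they lie within 1.5 percentage points) (Sunday's / Monday's / all alike)
2. final J, as a percentage of the E charged, in Sunday's
3. final J, as a percentage of the E charged, in Monday's

| flask | E | D | temperature | remark | time |
|---|---|---|---|---|---|
| ochre | 20 mM (fed, over 30 min) | 13 mM | 70 °C | run made earlier |  |
| blue | 20 mM (fed, over 30 min) | 30 mM | 88 °C | run made earlier |  |
| green | 10 mM (fed, over 30 min) | 20 mM | 70 °C | run made earlier |  |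
| Sunday's | 20 mM (fed, over 30 min) | 20.0 mM | 100 °C |  | 2.5 h |
| Monday's | 20 mM (fed, over 30 min) | 20.0 mM | 75 °C |  | 2.5 h |

| run | time / h | J / % |
|---|---|---|
| ochre | 1.00 | 66.9 |
| ochre | 2.00 | 80.1 |
| ochre | 6.00 | 85.4 |
| ochre | 12.0 | 79.7 |
| blue | 0.833 | 74.4 |
| blue | 2.00 | 74.3 |
| blue | 4.00 | 67.4 |
| blue | 5.00 | 60.7 |
| green | 2.00 | 62.6 |
| green | 4.00 | 65.8 |
| green | 8.00 | 61.7 |
| green | 12.0 | 55.3 |

(standard deviation of a reading: 1 percentage point)

- percentages count the E that a species holds: one J counts as two
- a reading or a percentage of J counts all its forms, free or not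

I ran the flask slowly in my head. In the first instants, E entered and pairs of E formed J, at a rate going as [E] squared. I suspected a loss to D, going as [E][D]. Dividing one rate by the other leaves [E]/[D], and time drops out. Ochre had a charge ratio of 1.54 and a best reading of 85.4%, above green's 65.8% at 0.500.

In the middle, J climbed. Ochre read 66.9% after 1.00 h and 80.1% after 2.00 h.

At the end, J fell in the green and blue readings. I took each E lost from J as one D lost, and divided that loss per hour by [D]. This drain is a pseudo-first-order constant for D:

green, 70 °C: 0.00800 h⁻¹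

blue, 88 °C: 0.0302 h⁻¹

Blue and green differed in their charges as well, yet I assumed a constant factor per degree and stretched these by it. Sunday's drain, the E lost per hour divided by [D], came to 0.0733 h⁻¹. Monday's came to 0.0116 h⁻¹.

Running green's last readings back to zero time left 2.55 mM unaccounted for, which I read as free E. Blue gave 3.33 mM and ochre 1.78 mM, and I kept green's. My reckoning subtracted free E and the drain from the charge:

Sunday's: free E 12.7%, drain 16.7%, J 70.5%

Monday's: free E 12.7%, drain 2.85%, J 84.4%

So I chose Monday's, which in my reckoning was ahead of Sunday's by 14 percentage points.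

The forecast gave Monday's, with 69% for Sunday's and 76% for Monday's, holding that “J decays slowly, and faster with more D”, and its Monday's figure lay below mine.

The flasks gave Monday's as the highest, with 68.1% in Sunday's and 81.4% in Monday's.

    2 E ⇌ J (K = 120 M⁻¹, k = 11.4 M⁻¹ min⁻¹, Ea = 72.0 kJ mol⁻¹, ΔH = −7.00 kJ mol⁻¹)
    E → Q (k = 4.02 × 10⁻⁵ min⁻¹, Ea = 129 kJ mol⁻¹)
    L ⇌ J, rate k3*(cs3 - [J]) while solid is left; crystals form when [J] > cs3 (solubility = 0.820 mM, k = 1.94 min⁻¹)
    E + D → G (k = 0.478 M⁻¹ min⁻¹, Ea = 74.0 kJ mol⁻¹)
    (constants at 100 °C)

My figures stood above these by 2.4 points and 3 points. A neighbour flask, like Sunday's but kept at 115 °C, takes the same reckoning. By my estimate its drain stretches to 0.222 h⁻¹, with D at 57.4% and J at 44.7%. That flask held D at 60%, E at 12.9% and J at 46.8%.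

The runs were computed with made-up constants; scatter was added.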